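## Retrosynthetic overview
- The C1 acid comes from a primary alcohol by late oxidation, and the phenol is released last from an aryl TIPS ether.
- C7–C8 is made by Cu-catalysed coupling of a chiral C1–C7 tosylate with a 15-arylpentadecyl Grignard reagent. That reagent comes from ω-pentadecalactone and anisole by Friedel–Crafts acylation and ionic hydrogenation.
- C5–C6 and the (E)-C3=C4 alkene come from a Johnson orthoester Claisen rearrangement of a 2-methylallylic alcohol, which consumes the C3 carbinol.
- The key C2–C3 bond is made by an intermolecular Evans boron syn-aldol of (R)-4-benzyl-3-propionyloxazolidin-2-one with methacrolein. This step sets the only stereocentre (C2, R).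
- No ring is formed. The benzene ring is bought as anisole, and the macrolactone is only opened.

Assumption: the SMILES is read as (2R,3E). Building blocks and intermediates are numbered, while auxiliary reagents (Bu2BOTf, TBSCl and the like) appear only on the Conditions and Reagents lines.

## Route

Step 1
Reactants: 1 (R)-4-benzyl-3-propionyloxazolidin-2-one; 2 methacrolein
Product: 5 (R)-4-benzyl-3-[(2R,3R)-3-hydroxy-2,4-dimethylpent-4-enoyl]oxazolidin-2-one, via Z-boron enolate 3 (not isolated), via boron aldolate 4 (not isolated)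
Conditions: Bu2BOTf (1.2 equiv), Et3N (1.4 equiv), CH2Cl2, 0 °C; 2 (2 equiv, freshly distilled), −78 → 0 °C; then pH 7 buffer, MeOH, 30% H2O2, 0 °C
Reagents that add atoms: none
Why: In this Evans syn-aldol the Z-boron enolate adds to the aldehyde through a Zimmerman–Traxler chair on the face opposite the benzyl group, which sets C2 as R (dr typically >95:5, minor isomers removed on crystalline 5) and C3 as R, a centre that is consumed later.

Step 2
Reactants: 5 aldol adduct
Product: 6 (2S,3R)-2,4-dimethylpent-4-ene-1,3-diol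
Conditions: LiBH4 (2 equiv), MeOH (2 equiv), THF, 0 °C
Reagents that add atoms: none
Why: This reductive auxiliary cleavage delivers hydride only to the activated exocyclic imide carbonyl and never deprotonates C2, so the centre keeps its geometry and its descriptor becomes S only through a CIP priority change.

Step 3
Reactants: 6 diol
Product: 7 (2S,3R)-1-(tert-butyldimethylsilyloxy)-2,4-dimethylpent-4-en-3-ol
Conditions: TBSCl (1.05 equiv), imidazole, CH2Cl2, 0 °C
Reagents that add atoms: tert-butyldimethylsilyl chloride `CC(C)(C)[Si](C)(C)Cl`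
Why: This silylation is sterically controlled, because the primary hydroxyl reacts far faster than the hindered secondary allylic hydroxyl that must stay free for step 4.

Step 4
Reactants: 7 mono-TBS ether; 8 triethyl orthoacetate
Product: 10 ethyl (4E,6R)-7-(tert-butyldimethylsilyloxy)-4,6-dimethylhept-4-enoate, via mixed ketene acetal 9 (not isolated)
Conditions: 8 (8 equiv), EtCO2H (10 mol %), 140 °C, EtOH distilled off
Reagents that add atoms: none
Why: In this Johnson orthoester Claisen rearrangement the chair [3,3] transition state places the CH(CH3)CH2OTBS group equatorial, away from the axial OEt, so the trisubstituted alkene forms E (typically >95:5), two carbons are added at the former =CH2, and the neighbouring methyl stereocentre is untouched.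

Step 5
Reactants: 10 ester
Product: 11 (4E,6R)-7-(tert-butyldimethylsilyloxy)-4,6-dimethylhept-4-en-1-ol
Conditions: LiAlH4, Et2O, 0 °C
Reagents that add atoms: none
Why: This hydride reduction of an unhindered ethyl ester leaves the isolated alkene and the TBS ether intact.

Step 6
Reactants: 11 alcohol
Product: 12 (4E,6R)-7-(tert-butyldimethylsilyloxy)-4,6-dimethylhept-4-en-1-yl 4-methylbenzenesulfonate
Conditions: TsCl, Et3N, DMAP (cat.), CH2Cl2, 0 °C → rt
Reagents that add atoms: p-toluenesulfonyl chloride `Cc1ccc(cc1)S(=O)(=O)Cl`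
Why: Sulfonylation of the primary alcohol gives a stable, unbranched electrophile suited to Cu-catalysed coupling.

Step 7
Reactants: 13 ω-pentadecalactone (oxacyclohexadecan-2-one)
Product: 14 15-bromopentadecanoic acid
Conditions: 33% HBr/AcOH, H2SO4 (cat.), 70 °C
Reagents that add atoms: hydrogen bromide `Br`
Why: This is an acid-mediated lactone opening in which bromide displaces the protonated acyloxy group at the primary CH2–O carbon (SN2) and delivers the crystalline ω-bromo acid.

Step 8
Reactants: 14 15-bromopentadecanoic acid; 15 anisole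
Product: 17 15-bromo-1-(4-methoxyphenyl)pentadecan-1-one, via acid chloride 16 (not isolated)
Conditions: (COCl)2, DMF (cat.), CH2Cl2, rt, concentrate; then 15 (1.5 equiv), AlCl3 (1.3 equiv), CH2Cl2, 0 °C
Reagents that add atoms: none
Why: Friedel–Crafts acylation of anisole is strongly para-selective and stops after one acylation, the primary bromide survives at 0 °C, and the trace ortho isomer is removed by recrystallisation.

Step 9
Reactants: 17 aryl ketone
Product: 18 1-(15-bromopentadecyl)-4-methoxybenzene
Conditions: Et3SiH (2.5 equiv), TFA, rt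
Reagents that add atoms: none
Why: In this ionic hydrogenation the protonated p-anisyl ketone and then the anisyl-stabilised benzylic cation each accept hydride from the silane, while the primary C–Br bond does not ionise.

Step 10
Reactants: 18 methyl ether
Product: 19 4-(15-bromopentadecyl)phenol
Conditions: BBr3 (1.3 equiv), CH2Cl2, −78 °C → rt; H2O
Reagents that add atoms: none
Why: The Lewis-acid aryl methyl ether cleavage is done here, before any alkene or stereocentre is present, so that the final phenol release can be mild.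

Step 11
Reactants: 19 phenol
Product: 20 [4-(15-bromopentadecyl)phenoxy]triisopropylsilane
Conditions: TIPSOTf, 2,6-lutidine, CH2Cl2, 0 °C
Reagents that add atoms: triisopropylsilyl triflate `CC(C)[Si](C(C)C)(C(C)C)OS(=O)(=O)C(F)(F)F`
Why: Fast O-silylation with a non-nucleophilic base spares the alkyl bromide and installs an aryl silyl ether that tolerates Grignard reagents and mild acid but is cleaved by fluoride.

Step 12
Reactants: 20 TIPS-protected bromide (1.5 equiv); 12 tosylate
Product: 22 tert-butyl{[(2R,3E)-2,4-dimethyl-22-(4-triisopropylsilyloxyphenyl)docos-3-en-1-yl]oxy}dimethylsilane, via Grignard reagent 21 (not isolated)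
Conditions: Mg (I2-activated), THF, 45 °C; then 12, Li2CuCl4 (5 mol %), THF, −78 °C → rt
Reagents that add atoms: none
Why: This Kochi–Schlosser Cu-catalysed sp3–sp3 cross-coupling joins a primary Grignard reagent to a primary tosylate (C7–C8), and both silyl ethers, the alkene and the remote C2 centre are unaffected.

Step 13
Reactants: 22 bis-silyl ether
Product: 23 (2R,3E)-2,4-dimethyl-22-(4-triisopropylsilyloxyphenyl)docos-3-en-1-ol
Conditions: CSA (10 mol %), MeOH–CH2Cl2 1:1, 0 °C
Reagents that add atoms: none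
Why: Acid-catalysed methanolysis removes the primary alkyl TBS ether quickly, whereas the weakly basic and bulky aryl TIPS ether is stable to acid.

Step 14
Reactants: 23 primary alcohol
Product: 25 (2R,3E)-2,4-dimethyl-22-(4-triisopropylsilyloxyphenyl)docos-3-enoic acid, via aldehyde 24 (not isolated)
Conditions: TEMPO (20 mol %), PhI(OAc)2 (2.5 equiv), CH2Cl2–H2O 2:1, 0 °C → rt
Reagents that add atoms: water `O`
Why: This TEMPO/PhI(OAc)2 oxidation is base-free and chlorine-free, and it hydrates and oxidises the enolisable β,γ-unsaturated aldehyde as it forms, so C2 is not epimerised and the alkene does not move into conjugation.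

Step 15
Reactants: 25 TIPS-protected acid
Product: 26 elenic acid, (2R,3E)-22-(4-hydroxyphenyl)-2,4-dimethyldocos-3-enoic acid
Conditions: TBAF–AcOH (1:1, 2 equiv), THF, 0 °C → rt
Reagents that add atoms: none
Why: Buffered fluoride desilylation of the aryl silyl ether avoids both the strong acid that would lactonise the β,γ-unsaturated acid and the strong base that would isomerise it.

## Compound list
1 | (R)-4-benzyl-3-propionyloxazolidin-2-one | `CCC(=O)N1[C@H](Cc2ccccc2)COC1=O` | starting material
2 | methacrolein | `CC(=C)C=O` | starting material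
3 | (R)-4-benzyl-3-[(Z)-1-(dibutylboryloxy)prop-1-enyl]oxazolidin-2-one (Z-boron enolate) | `C/C=C(\OB(CCCC)CCCC)N1[C@H](Cc2ccccc2)COC1=O` | intermediate
4 | O-dibutylboryl aldolate of 5 | `O=C(N1[C@H](Cc2ccccc2)COC1=O)[C@H](C)[C@@H](OB(CCCC)CCCC)C(C)=C` | intermediate
5 | (R)-4-benzyl-3-[(2R,3R)-3-hydroxy-2,4-dimethylpent-4-enoyl]oxazolidin-2-one | `O=C(N1[C@H](Cc2ccccc2)COC1=O)[C@H](C)[C@@H](O)C(C)=C` | intermediate
6 | (2S,3R)-2,4-dimethylpent-4-ene-1,3-diol | `OC[C@H](C)[C@@H](O)C(C)=C` | intermediate
7 | (2S,3R)-1-(tert-butyldimethylsilyloxy)-2,4-dimethylpent-4-en-3-ol | `CC(C)(C)[Si](C)(C)OC[C@H](C)[C@@H](O)C(C)=C` | intermediate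
8 | triethyl orthoacetate | `CC(OCC)(OCC)OCC` | starting material
9 | mixed ketene acetal (1-ethoxyvinyl ether of 7) | `CC(C)(C)[Si](C)(C)OC[C@H](C)[C@@H](OC(=C)OCC)C(C)=C` | intermediate
10 | ethyl (4E,6R)-7-(tert-butyldimethylsilyloxy)-4,6-dimethylhept-4-enoate | `CC(C)(C)[Si](C)(C)OC[C@H](C)/C=C(\C)CCC(=O)OCC` | intermediate
11 | (4E,6R)-7-(tert-butyldimethylsilyloxy)-4,6-dimethylhept-4-en-1-ol | `CC(C)(C)[Si](C)(C)OC[C@H](C)/C=C(\C)CCCO` | intermediate
12 | (4E,6R)-7-(tert-butyldimethylsilyloxy)-4,6-dimethylhept-4-en-1-yl tosylate | `CC(C)(C)[Si](C)(C)OC[C@H](C)/C=C(\C)CCCOS(=O)(=O)c1ccc(C)cc1` | intermediate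
13 | ω-pentadecalactone | `O=C1CCCCCCCCCCCCCCO1` | starting material
14 | 15-bromopentadecanoic acid | `OC(=O)CCCCCCCCCCCCCCBr` | intermediate
15 | anisole | `COc1ccccc1` | starting material
16 | 15-bromopentadecanoyl chloride | `ClC(=O)CCCCCCCCCCCCCCBr` | intermediate
17 | 15-bromo-1-(4-methoxyphenyl)pentadecan-1-one | `COc1ccc(cc1)C(=O)CCCCCCCCCCCCCCBr` | intermediate
18 | 1-(15-bromopentadecyl)-4-methoxybenzene | `COc1ccc(CCCCCCCCCCCCCCCBr)cc1` | intermediate
19 | 4-(15-bromopentadecyl)phenol | `Oc1ccc(CCCCCCCCCCCCCCCBr)cc1` | intermediate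
20 | [4-(15-bromopentadecyl)phenoxy]triisopropylsilane | `CC(C)[Si](Oc1ccc(CCCCCCCCCCCCCCCBr)cc1)(C(C)C)C(C)C` | intermediate
21 | 15-(4-triisopropylsilyloxyphenyl)pentadecylmagnesium bromide | `CC(C)[Si](Oc1ccc(CCCCCCCCCCCCCCC[Mg]Br)cc1)(C(C)C)C(C)C` | intermediate
22 | tert-butyl{[(2R,3E)-2,4-dimethyl-22-(4-triisopropylsilyloxyphenyl)docos-3-en-1-yl]oxy}dimethylsilane | `CC(C)(C)[Si](C)(C)OC[C@H](C)/C=C(\C)CCCCCCCCCCCCCCCCCCc1ccc(O[Si](C(C)C)(C(C)C)C(C)C)cc1` | intermediate
23 | (2R,3E)-2,4-dimethyl-22-(4-triisopropylsilyloxyphenyl)docos-3-en-1-ol | `OC[C@H](C)/C=C(\C)CCCCCCCCCCCCCCCCCCc1ccc(O[Si](C(C)C)(C(C)C)C(C)C)cc1` | intermediate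
24 | (2R,3E)-2,4-dimethyl-22-(4-triisopropylsilyloxyphenyl)docos-3-enal | `O=C[C@H](C)/C=C(\C)CCCCCCCCCCCCCCCCCCc1ccc(O[Si](C(C)C)(C(C)C)C(C)C)cc1` | intermediate
25 | (2R,3E)-2,4-dimethyl-22-(4-triisopropylsilyloxyphenyl)docos-3-enoic acid | `OC(=O)[C@H](C)/C=C(\C)CCCCCCCCCCCCCCCCCCc1ccc(O[Si](C(C)C)(C(C)C)C(C)C)cc1` | intermediate
26 | elenic acid, (2R,3E)-22-(4-hydroxyphenyl)-2,4-dimethyldocos-3-enoic acid | `C/C(=C\[C@@H](C)C(=O)O)CCCCCCCCCCCCCCCCCCc1ccc(O)cc1` | target

## Totals and risks
Total step count: 15. Longest linear sequence: 10 steps (steps 1–6, then 12–15). The arene arm contributes steps 7–11.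

**Step 12 (Cu-catalysed coupling).**
- Risk: Grignard formation from the waxy bromide can be sluggish, Wurtz dimer can form, and the tosylate can exchange to bromide.
- The fallback replaces the sp3–sp3 coupling by olefination followed by chemoselective saturation. It sets out from 20 and 11 and comes back at 22.
- Bromide 20 is heated with PPh3 in MeCN to give the phosphonium bromide F1.
- Alcohol 11 is oxidised with Dess–Martin periodinane/NaHCO3 to the non-epimerisable γ,δ-unsaturated aldehyde F2.
- NaHMDS in THF at −78 °C converts F1 into the ylide F3, which condenses with F2 to give the (3E,7Z)-diene F4.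
- Diimide (2-nitrobenzenesulfonyl hydrazide, Et3N, CH2Cl2, rt) reduces the 1,2-disubstituted C7=C8 bond far faster than the trisubstituted C3=C4 bond, and this gives 22.

**Step 4 (Johnson–Claisen rearrangement).**
- Risk: at 140 °C with acid the silyl group can migrate or be lost, the alcohol can dehydrate, and conversion can be incomplete.
- The fallback replaces the acidic thermal orthoester process by an anionic ester-enolate rearrangement of a different substrate. It sets out from 7 and comes back at 11, so 10 is bypassed.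
- Alcohol 7 is acetylated (Ac2O, pyridine, DMAP) to the acetate F5.
- LDA in THF at −78 °C followed by TBSCl/DMPU gives the silyl ketene acetal F6.
- On warming to rt, F6 undergoes the Ireland–Claisen [3,3] shift through the same equatorial chair to the (E)-silyl ester F7.
- Crude F7 is reduced with LiAlH4 in Et2O to 11.

**Step 14 (oxidation through the enolisable β,γ-unsaturated aldehyde).**
- Risk: partial epimerisation at C2 or traces of the conjugated isomer.
- The fallback does not rely on the oxidation staying stereochemically clean. It restores purity by covalent diastereomer separation. It sets out from 25 of eroded purity and comes back at pure 25.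
- Acid 25 is treated with PivCl/Et3N in THF at −20 °C to give the mixed pivalic anhydride F8.
- LiCl and (R)-4-benzyloxazolidin-2-one (the auxiliary recovered in step 2) convert F8 into the imide F9.
- F9 is separated on silica from its (2S)-epimer F10 and from any conjugated isomer.
- LiOH/H2O2 in THF–H2O at 0 °C cleaves F9 back to 25 without touching C2. Any aryl TIPS loss at this point is harmless, because step 15 removes that group anyway.

## Further compounds
F1 | step 12 | [15-(4-triisopropylsilyloxyphenyl)pentadecyl]triphenylphosphonium bromide | `CC(C)[Si](Oc1ccc(CCCCCCCCCCCCCCC[P+](c2ccccc2)(c2ccccc2)c2ccccc2)cc1)(C(C)C)C(C)C.[Br-]`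
F2 | step 12 | (4E,6R)-7-(tert-butyldimethylsilyloxy)-4,6-dimethylhept-4-enal | `CC(C)(C)[Si](C)(C)OC[C@H](C)/C=C(\C)CCC=O`
F3 | step 12 | [15-(4-triisopropylsilyloxyphenyl)pentadecylidene]triphenylphosphorane | `CC(C)[Si](Oc1ccc(CCCCCCCCCCCCCCC=P(c2ccccc2)(c2ccccc2)c2ccccc2)cc1)(C(C)C)C(C)C`
F4 | step 12 | tert-butyl{[(2R,3E,7Z)-2,4-dimethyl-22-(4-triisopropylsilyloxyphenyl)docosa-3,7-dien-1-yl]oxy}dimethylsilane | `CC(C)(C)[Si](C)(C)OC[C@H](C)/C=C(\C)CC/C=C\CCCCCCCCCCCCCCc1ccc(O[Si](C(C)C)(C(C)C)C(C)C)cc1`
F5 | step 4 | (2S,3R)-1-(tert-butyldimethylsilyloxy)-2,4-dimethylpent-4-en-3-yl acetate | `CC(C)(C)[Si](C)(C)OC[C@H](C)[C@@H](OC(C)=O)C(C)=C`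
F6 | step 4 | tert-butyldimethylsilyl ketene acetal of F5 | `CC(C)(C)[Si](C)(C)OC[C@H](C)[C@@H](OC(=C)O[Si](C)(C)C(C)(C)C)C(C)=C`
F7 | step 4 | tert-butyldimethylsilyl (4E,6R)-7-(tert-butyldimethylsilyloxy)-4,6-dimethylhept-4-enoate | `CC(C)(C)[Si](C)(C)OC[C@H](C)/C=C(\C)CCC(=O)O[Si](C)(C)C(C)(C)C`
F8 | step 14 | mixed pivalic anhydride of 25 | `CC(C)(C)C(=O)OC(=O)[C@H](C)/C=C(\C)CCCCCCCCCCCCCCCCCCc1ccc(O[Si](C(C)C)(C(C)C)C(C)C)cc1`
F9 | step 14 | (R)-4-benzyl-3-[(2R,3E)-2,4-dimethyl-22-(4-triisopropylsilyloxyphenyl)docos-3-enoyl]oxazolidin-2-one | `O=C(N1[C@H](Cc2ccccc2)COC1=O)[C@H](C)/C=C(\C)CCCCCCCCCCCCCCCCCCc1ccc(O[Si](C(C)C)(C(C)C)C(C)C)cc1`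
F10 | step 14 | (R)-4-benzyl-3-[(2S,3E)-2,4-dimethyl-22-(4-triisopropylsilyloxyphenyl)docos-3-enoyl]oxazolidin-2-one (discarded epimer) | `O=C(N1[C@H](Cc2ccccc2)COC1=O)[C@@H](C)/C=C(\C)CCCCCCCCCCCCCCCCCCc1ccc(O[Si](C(C)C)(C(C)C)C(C)C)cc1`
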